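(All runs were computed from invented constants, and the scatter is random.)

- A small charge, 1 mol% of free catalyst on c(substrate) = 0.050 M, was to stand for 25 h, and I had to choose which of cedar, alder and maple to keep, so I needed a figure for each temperature.

| flask | substrate | free catalyst | temperature | remark | time |
|---|---|---|---|---|---|
| noon | 0.025 M | 1 mol% | 2 °C | run made earlier |  |
| dusk | 0.038 M | 1 mol% | 19 °C | run made earlier |  |
| winter | 0.050 M | 0.5 mol% | 2 °C | run made earlier |  |
| cedar | 0.050 M | 1 mol% | 25 °C |  | 25 h |
| alder | 0.050 M | 1 mol% | 10 °C |  | 25 h |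
| maple | 0.050 M | 1 mol% | −5 °C |  | 25 h |

| run | time / h | product / % |
|---|---|---|
| noon | 8.00 | 0 |
| noon | 15.0 | 0.3 |
| noon | 25.0 | 3.0 |
| noon | 30.0 | 2.3 |
| noon | 40.0 | 3.4 |
| noon | 50.0 | 3.1 |
| dusk | 1.00 | 0.1 |
| dusk | 3.00 | 2.3 |
| dusk | 5.00 | 4.2 |
| dusk | 8.00 | 6.0 |
| dusk | 12.0 | 6.3 |
| dusk | 15.0 | 10.8 |
| winter | 10.0 | 1.4 |
| winter | 20.0 | 3.4 |
| winter | 30.0 | 0 |
| winter | 40.0 | 0 |
| winter | 50.0 | 1.1 |

(each reading ± 1 percentage point)

- the analysis behind the earlier runs scatters by 1 percentage point, standard deviation

* the best flask by amount of product, in percent of the substrate charged; "all alike" if 1.5 percentage points covers them all (cedar / alder / maple / all alike)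
* amount of product at the end, in percent of the substrate charged, cedar
* amount of product at the end, in percent of the substrate charged, alder
* amount of product at the end, in percent of the substrate charged, maple

- The noon and dusk runs held the same loading as these flasks, 1 mol%, at different temperatures, so I compared their slopes.
- Between 3.00 h and 15.0 h, the dusk run gained a fraction of its charge at 0.00708 h⁻¹. Between 15.0 h and 50.0 h, the noon run gained at 8.00 × 10⁻⁴ h⁻¹.
- Their quotient was 8.85, my warming ratio, a temperature coefficient: the factor the fractional rate gained from the noon run at 2 °C to the dusk run at 19 °C at equal loading, with time divided out. The two runs also differed in c(substrate), 0.025 M against 0.038 M, and the ratio carried that difference with it. It was a reading from two points per run, each with a scatter of 1 percentage point, so I held it loosely.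
- I scaled the dusk slope by the warming ratio, raised to each flask's temperature gap from dusk over the gap from noon to dusk, and let substrate fall first order at that rate.
- My reckoning gave 31.8% for cedar, 5.43% for alder and 0.811% for maple. Cedar stood highest in my reckoning, so I kept cedar.
- The forecast gave 20% for cedar, 7% for alder and 1.5% for maple, and it named cedar as best: “The warmest flask should win clearly”. Its cedar figure was lower than mine.
- The flasks gave 29.8% in cedar, 5.34% in alder and 0.558% in maple, so cedar was best.

    substrate + free catalyst → catalyst intermediate A (k = 270 L mol⁻¹ h⁻¹, Ea = 55.0 kJ mol⁻¹)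
    catalyst intermediate A ⇌ catalyst intermediate B (K = 1.70, k = 12.0 h⁻¹, Ea = 94.0 kJ mol⁻¹, ΔH = −42.0 kJ mol⁻¹)
    catalyst intermediate B ⇌ free catalyst + product (K = 0.940 M, k = 2.40 h⁻¹, Ea = 92.0 kJ mol⁻¹, ΔH = −32.0 kJ mol⁻¹)
    (constants at 25 °C)

- Cedar ended 2 points below my figure and 9.8 points above the forecast. I carried the warming ratio, 8.85, to a flask like alder kept at 35 °C, scaling the dusk slope as before, and reckoned 74.8% of product at 25 h. That flask held 72.1% of product, with 27.2% of the substrate still there.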